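The synthesis rests on cutting the C4a–C5 bond of ring A in the apigenin half, the flavone unit without the methoxy group. This ring is a benzene oxygenated at C5, C7 and C8a and acylated at C4a, the aromatised fold of a linear tetraketide. Before ring C closes it is symmetric, so the fold has no regiochemical ambiguity. In one operation Mg(OMe)2 opens a 4-hydroxy-2-pyranone and recloses the liberated chain by C-acylation. This delivers carbocyclic ring A as a 2',4',6'-trihydroxychalcone. The precursor is triacetic acid lactone acylated at its 6-methyl carbon by an E-cinnamoyl group whose aryl ring already bears the complete, benzyl-protected acacetin half.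

Key step: step 10

Remarks on the chemistry
- Assumption: the target SMILES holds no stereodescriptor, so the C3'–C8'' biaryl axis is taken as stereochemically undefined. The only stereo-elements on the way are E-alkenes and racemic sp3 carbons in two transient species, all erased by the end of step 11.
- Locants: unprimed (rings A and C) and primed (ring B) belong to the apigenin half. Double-primed (chromenone) and triple-primed (anisyl ring) belong to the acacetin half.
- The two ortho carbons of the chalcone phloroglucinol ring are equivalent. The bond made in the key step (C1'–C2' of the chalcone) therefore becomes C4a–C5 or, with equal right, C4a–C8a once ring C is closed. It is called C4a–C5 here.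
- Ar* = 4-(benzyloxy)-3-[5,7-bis(benzyloxy)-2-(4-methoxyphenyl)-4-oxo-4H-chromen-8-yl]phenyl.
- Design choices:
  - (a) The acacetin flavone is finished before the biaryl coupling, so no aldehyde or enone meets the enolate chemistry of the flavone synthesis.
  - (b) The cinnamoyl donor is an N-methoxy-N-methylamide installed on the small bromoarene. This saves an acid-activation sequence and keeps the acidic product from quenching the dianion.
  - (c) The pyranone 4-OH stays free, because an O-alkyl group there could be exchanged by methoxide or end up as an unwanted 7-ether.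
  - (d) The benzyl groups leave by hydrogenolysis, so the single methyl ether never meets a Lewis acid.

Step 1
Reactants: 1 2,4,6-trihydroxyacetophenone
Product: 2 1-[2,4-bis(benzyloxy)-6-hydroxyphenyl]ethanone
Conditions: BnBr (2.1 equiv), K2CO3, DMF, 60 °C
Reagents that add atoms: benzyl bromide, BrCc1ccccc1
Why: Williamson etherification in which the 4-OH and one of the two equivalent ortho-OH groups are alkylated, whereas the remaining ortho-OH is tied up in a hydrogen bond to the acetyl oxygen and is too poor a nucleophile to react with the limited amount of BnBr.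

Step 2
Reactants: 2 1-[2,4-bis(benzyloxy)-6-hydroxyphenyl]ethanone
Product: 3 1-[4,6-bis(benzyloxy)-2-hydroxy-3-iodophenyl]ethanone
Conditions: NIS (1.0 equiv), TFA (cat.), MeCN, 0 °C to rt
Reagents that add atoms: N-iodosuccinimide, O=C1CCC(=O)N1I
Why: Electrophilic aromatic iodination: C3 and C5 are both activated by three oxygen donors, but C3 sits next to the small free OH while C5 is wedged between two benzyloxy groups, so iodine should enter at C3, the carbon that becomes C8'' of the acacetin unit.

Step 3
Reactants: 3 1-[4,6-bis(benzyloxy)-2-hydroxy-3-iodophenyl]ethanone; 4 4-methoxybenzoyl chloride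
Product: 6 1-[4,6-bis(benzyloxy)-2-hydroxy-3-iodophenyl]-3-(4-methoxyphenyl)propane-1,3-dione, via dilithio enolate 5 (not isolated)
Conditions: LiN(SiMe3)2 (3.3 equiv), THF, −78 to −10 °C; 4 (1.05 equiv), −78 °C to rt; aq. HCl
Reagents that add atoms: none
Why: One-flask variant of the Baker–Venkataraman aroyl transfer: the preformed phenoxide–enolate 5 is aroylated at carbon, any O-aroyl ester formed on the side is carried to the same 1,3-diketone by the excess base, and a lithium amide does not disturb the aryl iodide, which has no ortho hydrogen.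

Step 4
Reactants: 6 1-[4,6-bis(benzyloxy)-2-hydroxy-3-iodophenyl]-3-(4-methoxyphenyl)propane-1,3-dione
Product: 7 5,7-bis(benzyloxy)-8-iodo-2-(4-methoxyphenyl)-4H-chromen-4-one
Conditions: NaOAc, AcOH, 110 °C
Reagents that add atoms: none
Why: Cyclodehydration that ends the Baker–Venkataraman flavone synthesis: the phenol adds to the anisoyl carbonyl of the enolised diketone (6-exo-trig) and loss of water gives the aromatic 4-pyranone, the acetate buffer being too mild to cleave benzyl ethers or the C–I bond.

Step 5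
Reactants: 8 3-bromo-4-hydroxybenzaldehyde
Product: 9 4-(benzyloxy)-3-bromobenzaldehyde
Conditions: BnBr (1.1 equiv), K2CO3, DMF, rt
Reagents that add atoms: benzyl bromide, BrCc1ccccc1
Why: Williamson etherification of an acidic para-formylphenol, with no other nucleophilic site in the molecule.

Step 6
Reactants: 9 4-(benzyloxy)-3-bromobenzaldehyde; 10 N-methoxy-N-methyl-2-(triphenylphosphoranylidene)acetamide
Product: 11 (E)-3-[4-(benzyloxy)-3-bromophenyl]-N-methoxy-N-methylprop-2-enamide
Conditions: toluene, 80 °C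
Reagents that add atoms: none
Why: Wittig olefination with a carbonyl-stabilised ylide, which needs no added base and with aromatic aldehydes delivers the E-alkene.

Step 7
Reactants: 11 (E)-3-[4-(benzyloxy)-3-bromophenyl]-N-methoxy-N-methylprop-2-enamide
Product: 12 (E)-3-[4-(benzyloxy)-3-(4,4,5,5-tetramethyl-1,3,2-dioxaborolan-2-yl)phenyl]-N-methoxy-N-methylprop-2-enamide
Conditions: B2pin2, PdCl2(dppf) (cat.), KOAc, 1,4-dioxane, 85 °C
Reagents that add atoms: bis(pinacolato)diboron, CC1(C)OB(OC1(C)C)B1OC(C)(C)C(C)(C)O1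
Why: Miyaura borylation: zerovalent palladium inserts into the C–Br bond and acetate-assisted transmetalation with B2pin2 delivers the aryl boronate, under conditions that tolerate the unsaturated amide and the benzyl ether.

Step 8
Reactants: 7 5,7-bis(benzyloxy)-8-iodo-2-(4-methoxyphenyl)-4H-chromen-4-one; 12 (E)-3-[4-(benzyloxy)-3-(4,4,5,5-tetramethyl-1,3,2-dioxaborolan-2-yl)phenyl]-N-methoxy-N-methylprop-2-enamide
Product: 13 (E)-3-Ar*-N-methoxy-N-methylprop-2-enamide
Conditions: Pd(OAc)2 (cat.), SPhos, K3PO4, 1,4-dioxane–H2O, 90 °C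
Reagents that add atoms: none
Why: Suzuki–Miyaura coupling: the reactive C8''–I bond undergoes fast oxidative addition and the bulky, electron-rich SPhos ligand drives transmetalation and reductive elimination to the tri-ortho-substituted biaryl, while flavone, amide and benzyl ethers are inert to aqueous K3PO4.

Step 9
Reactants: 13 (E)-3-Ar*-N-methoxy-N-methylprop-2-enamide; 14 4-hydroxy-6-methyl-2H-pyran-2-one (triacetic acid lactone)
Product: 17 4-hydroxy-6-[(E)-2-oxo-4-Ar*-but-3-en-1-yl]-2H-pyran-2-one, via dilithiated pyranone 15 (not isolated), via tetrahedral lithium adduct 16 (not isolated)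
Conditions: 14 (2.5 equiv), LiN(i-Pr)2 (4.9 equiv), THF–DMPU, −78 to −30 °C; 13, −78 to −20 °C; aq. HCl
Reagents that add atoms: none
Why: Weinreb ketone synthesis applied to the known acylation of the triacetic acid lactone dianion at its 6-methyl carbon: the hard terminal carbanion of 15 adds 1,2 to the amide carbonyl, and the lithium-chelated adduct 16 releases the acidic ketone only on quenching, so over-addition and proton transfer to unreacted dianion are avoided and the donor-deactivated flavone carbonyl is left alone.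

Step 10
Reactants: 17 4-hydroxy-6-[(E)-2-oxo-4-Ar*-but-3-en-1-yl]-2H-pyran-2-one
Product: 19 (E)-3-Ar*-1-(2,4,6-trihydroxyphenyl)prop-2-en-1-one, via ring-opened triketo ester 18 (not isolated)
Conditions: Mg(OMe)2 (8 equiv), MeOH–THF, 65 °C, under argon; then cold 1 M HCl
Reagents that add atoms: none
Why: Methoxide adds to the lactone carbonyl (C2 of the pyranone) and cleaves the C2–O1 bond, unmasking the tetraketide as methyl triketo ester 18, which magnesium holds as a chelated poly-enolate. The carbanion at C6 of that chain, the methylene between the cinnamoyl ketone C7 and the C5 carbonyl, then attacks the ester carbon C1, methoxide leaves and threefold enolisation aromatises the new ring, so that 17 and 19 are isomers and all six carbons and three oxygens of the lactone end up in ring A. The closest known reaction type is the biomimetic Claisen (Dieckmann-type) cyclisation of 6-(2-oxoalkyl)-4-hydroxy-2-pyranones and 3,5,7-triketo esters to C-acylphloroglucinols under Mg(OMe)2. The single ring closes by a 6-exo-trig acyl substitution (enolexo with respect to the C6=C7 enolate) and forms the bond that becomes C4a–C5; no stereocentre is created and the E-alkene is untouched. The selectivity needed is C6-to-C1 acylation over C2-to-C7 aldol closure (the resorcylate fold) and over internal Michael addition to the enone. It is secured because divalent magnesium keeps the C3, C5 and C7 carbonyls enolised and therefore poor acceptors, anhydrous methoxide keeps C1 an ester instead of an inert carboxylate, additions to the enone are reversible whereas aromatisation drains the Claisen path, and the symmetry of the product ring removes any regiochemical issue.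

Step 11
Reactants: 19 (E)-3-Ar*-1-(2,4,6-trihydroxyphenyl)prop-2-en-1-one
Product: 21 2-Ar*-5,7-dihydroxy-4H-chromen-4-one (4',5'',7''-tri-O-benzylpodocarpusflavone A), via racemic flavanone 20 (not isolated)
Conditions: I2 (10 mol %), DMSO, 120 °C
Reagents that add atoms: none
Why: Iodine-catalysed oxidative cyclisation of a 2'-hydroxychalcone: oxa-Michael closure (6-endo-trig) gives flavanone 20, iodination at C3 and loss of HI install the C2=C3 bond while DMSO reoxidises HI to I2, either ortho-OH of the symmetric ring gives the same flavone, and any chalcone already isomerised to 20 during the work-up of step 10 converges on the same product.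

Step 12
Reactants: 21 2-Ar*-5,7-dihydroxy-4H-chromen-4-one
Product: 22 podocarpusflavone A
Conditions: H2 (1 atm), 10% Pd/C, THF–MeOH, rt
Reagents that add atoms: none
Why: Catalytic hydrogenolysis of the three benzylic C–O bonds, which leaves the aryl methyl ether and the vinylogous-ester C2=C3 bonds of both flavones untouched, so the single OMe of the target is never at risk.

Compound list
1 | 2,4,6-trihydroxyacetophenone | CC(=O)c1c(O)cc(O)cc1O | starting material
2 | 1-[2,4-bis(benzyloxy)-6-hydroxyphenyl]ethanone | CC(=O)c1c(O)cc(OCc2ccccc2)cc1OCc1ccccc1 | intermediate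
3 | 1-[4,6-bis(benzyloxy)-2-hydroxy-3-iodophenyl]ethanone | CC(=O)c1c(O)c(I)c(OCc2ccccc2)cc1OCc1ccccc1 | intermediate
4 | 4-methoxybenzoyl chloride | COc1ccc(C(=O)Cl)cc1 | starting material
5 | dilithium phenoxide–enolate of 3 (not isolated) | [Li+].[Li+].C=C([O-])c1c([O-])c(I)c(OCc2ccccc2)cc1OCc1ccccc1 | intermediate
6 | 1-[4,6-bis(benzyloxy)-2-hydroxy-3-iodophenyl]-3-(4-methoxyphenyl)propane-1,3-dione | COc1ccc(cc1)C(=O)CC(=O)c1c(O)c(I)c(OCc2ccccc2)cc1OCc1ccccc1 | intermediate
7 | 5,7-bis(benzyloxy)-8-iodo-2-(4-methoxyphenyl)-4H-chromen-4-one | COc1ccc(cc1)-c1cc(=O)c2c(OCc3ccccc3)cc(OCc3ccccc3)c(I)c2o1 | intermediate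
8 | 3-bromo-4-hydroxybenzaldehyde | O=Cc1ccc(O)c(Br)c1 | starting material
9 | 4-(benzyloxy)-3-bromobenzaldehyde | O=Cc1ccc(OCc2ccccc2)c(Br)c1 | intermediate
10 | N-methoxy-N-methyl-2-(triphenylphosphoranylidene)acetamide | CON(C)C(=O)C=P(c1ccccc1)(c1ccccc1)c1ccccc1 | starting material
11 | (E)-3-[4-(benzyloxy)-3-bromophenyl]-N-methoxy-N-methylprop-2-enamide | CON(C)C(=O)/C=C/c1ccc(OCc2ccccc2)c(Br)c1 | intermediate
12 | (E)-3-[4-(benzyloxy)-3-(4,4,5,5-tetramethyl-1,3,2-dioxaborolan-2-yl)phenyl]-N-methoxy-N-methylprop-2-enamide | CON(C)C(=O)/C=C/c1ccc(OCc2ccccc2)c(B2OC(C)(C)C(C)(C)O2)c1 | intermediate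
13 | (E)-3-Ar*-N-methoxy-N-methylprop-2-enamide | CON(C)C(=O)/C=C/c1ccc(OCc2ccccc2)c(-c2c(OCc3ccccc3)cc(OCc3ccccc3)c3c(=O)cc(-c4ccc(OC)cc4)oc23)c1 | intermediate
14 | 4-hydroxy-6-methyl-2H-pyran-2-one (triacetic acid lactone) | Cc1cc(O)cc(=O)o1 | starting material
15 | dilithium salt of 14, 4-olate and 6-methyl carbanion (not isolated) | [Li+].[Li+].[CH2-]c1cc([O-])cc(=O)o1 | intermediate
16 | dilithium tetrahedral adduct of 15 and 13, racemic at the hemiaminal carbon, centre lost on collapse (not isolated) | [Li+].[Li+].CON(C)C([O-])(Cc1cc([O-])cc(=O)o1)/C=C/c1ccc(OCc2ccccc2)c(-c2c(OCc3ccccc3)cc(OCc3ccccc3)c3c(=O)cc(-c4ccc(OC)cc4)oc23)c1 | intermediate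
17 | 4-hydroxy-6-[(E)-2-oxo-4-Ar*-but-3-en-1-yl]-2H-pyran-2-one | O=c1cc(O)cc(CC(=O)/C=C/c2ccc(OCc3ccccc3)c(-c3c(OCc4ccccc4)cc(OCc4ccccc4)c4c(=O)cc(-c5ccc(OC)cc5)oc34)c2)o1 | intermediate
18 | methyl (E)-9-Ar*-3,5,7-trioxonon-8-enoate, magnesium chelate in the flask, drawn in the neutral triketo form (not isolated) | COC(=O)CC(=O)CC(=O)CC(=O)/C=C/c1ccc(OCc2ccccc2)c(-c2c(OCc3ccccc3)cc(OCc3ccccc3)c3c(=O)cc(-c4ccc(OC)cc4)oc23)c1 | intermediate
19 | (E)-3-Ar*-1-(2,4,6-trihydroxyphenyl)prop-2-en-1-one | O=C(/C=C/c1ccc(OCc2ccccc2)c(-c2c(OCc3ccccc3)cc(OCc3ccccc3)c3c(=O)cc(-c4ccc(OC)cc4)oc23)c1)c1c(O)cc(O)cc1O | intermediate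
20 | 2-Ar*-5,7-dihydroxychroman-4-one, racemic at C2 (not isolated) | O=C1CC(c2ccc(OCc3ccccc3)c(-c3c(OCc4ccccc4)cc(OCc4ccccc4)c4c(=O)cc(-c5ccc(OC)cc5)oc34)c2)Oc2cc(O)cc(O)c12 | intermediate
21 | 2-Ar*-5,7-dihydroxy-4H-chromen-4-one (4',5'',7''-tri-O-benzylpodocarpusflavone A) | O=c1cc(-c2ccc(OCc3ccccc3)c(-c3c(OCc4ccccc4)cc(OCc4ccccc4)c4c(=O)cc(-c5ccc(OC)cc5)oc34)c2)oc2cc(O)cc(O)c12 | intermediate
22 | podocarpusflavone A | COc1ccc(-c2cc(=O)c3c(O)cc(O)c(-c4cc(-c5cc(=O)c6c(O)cc(O)cc6o5)ccc4O)c3o2)cc1 | target

Total step count: 12.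
Longest linear sequence: 9 steps (1, 2, 3, 4, 8, 9, 10, 11, 12, from 1). The side branch 5, 6, 7 joins at step 8.

Steps most likely to fail

1. Step 10.
   - The opened chain may fold in the aldol sense (C2 onto the C7 ketone).
   - An internal enolate may add to the enone.
   - The deprotonated pyranone may resist methanolysis altogether.
   - The fallback brings ring A in preformed. It sets out from 9, uses 7 and 2 as partners, and comes back to the route at 22. Miyaura borylation of 9 (B2pin2, PdCl2(dppf), KOAc, 1,4-dioxane) should give 4-(benzyloxy)-3-(4,4,5,5-tetramethyl-1,3,2-dioxaborolan-2-yl)benzaldehyde F1. Suzuki–Miyaura coupling with 7 under the conditions of step 8 should give the biaryl aldehyde Ar*-CHO F2. Claisen–Schmidt condensation with 2 (KOH, EtOH–THF, rt) should give (E)-3-Ar*-1-[2,4-bis(benzyloxy)-6-hydroxyphenyl]prop-2-en-1-one F3. Catalytic I2 in DMSO should close it to 2-Ar*-5,7-bis(benzyloxy)-4H-chromen-4-one F4. Hydrogenolysis as in step 12 then gives 22.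

2. Step 9.
   - Conjugate addition may compete with carbonyl addition.
   - The carbanion may attack C2'' or C4'' of the acacetin chromenone.
   - The dianion may precipitate, giving low conversion.
   - The fallback replaces acylation by aldehyde addition and oxidation. It sets out from 13 and comes back at 17. Reduction with i-Bu2AlH (1.1 equiv, CH2Cl2, −78 °C) should give (E)-3-Ar*-prop-2-enal F5, a far stronger and harder electrophile than the amide. Addition of 15 at −78 °C should give racemic 4-hydroxy-6-[(E)-2-hydroxy-4-Ar*-but-3-en-1-yl]-2H-pyran-2-one F6. Oxidation of the allylic alcohol with MnO2 (CH2Cl2–THF, rt) then gives 17.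

3. Step 11.
   - The unprotected phloroglucinol ring may undergo electrophilic iodination.
   - HI may partly cleave the peri benzyl ether.
   - The free phenols may degrade oxidatively in hot DMSO.
   - The fallback separates ring closure from dehydrogenation and masks the phenols. It sets out from 19 and comes back at 21. First 19 is isomerised on purpose to flavanone 20 (NaOAc, EtOH, reflux), which is isolated. Ac2O, pyridine and DMAP should give 2-Ar*-4-oxochroman-5,7-diyl diacetate F7. DDQ in refluxing 1,4-dioxane should dehydrogenate C2–C3 by hydride abstraction to 2-Ar*-4-oxo-4H-chromene-5,7-diyl diacetate F8. K2CO3 in MeOH–THF then removes the acetates to give 21.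

Further compounds
F1 | step 10 | 4-(benzyloxy)-3-(4,4,5,5-tetramethyl-1,3,2-dioxaborolan-2-yl)benzaldehyde | O=Cc1ccc(OCc2ccccc2)c(B2OC(C)(C)C(C)(C)O2)c1
F2 | step 10 | 4-(benzyloxy)-3-[5,7-bis(benzyloxy)-2-(4-methoxyphenyl)-4-oxo-4H-chromen-8-yl]benzaldehyde (Ar*-CHO) | O=Cc1ccc(OCc2ccccc2)c(-c2c(OCc3ccccc3)cc(OCc3ccccc3)c3c(=O)cc(-c4ccc(OC)cc4)oc23)c1
F3 | step 10 | (E)-3-Ar*-1-[2,4-bis(benzyloxy)-6-hydroxyphenyl]prop-2-en-1-one | O=C(/C=C/c1ccc(OCc2ccccc2)c(-c2c(OCc3ccccc3)cc(OCc3ccccc3)c3c(=O)cc(-c4ccc(OC)cc4)oc23)c1)c1c(O)cc(OCc2ccccc2)cc1OCc1ccccc1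
F4 | step 10 | 2-Ar*-5,7-bis(benzyloxy)-4H-chromen-4-one | O=c1cc(-c2ccc(OCc3ccccc3)c(-c3c(OCc4ccccc4)cc(OCc4ccccc4)c4c(=O)cc(-c5ccc(OC)cc5)oc34)c2)oc2cc(OCc3ccccc3)cc(OCc3ccccc3)c12
F5 | step 9 | (E)-3-Ar*-prop-2-enal | O=C/C=C/c1ccc(OCc2ccccc2)c(-c2c(OCc3ccccc3)cc(OCc3ccccc3)c3c(=O)cc(-c4ccc(OC)cc4)oc23)c1
F6 | step 9 | 4-hydroxy-6-[(E)-2-hydroxy-4-Ar*-but-3-en-1-yl]-2H-pyran-2-one, racemic | O=c1cc(O)cc(CC(O)/C=C/c2ccc(OCc3ccccc3)c(-c3c(OCc4ccccc4)cc(OCc4ccccc4)c4c(=O)cc(-c5ccc(OC)cc5)oc34)c2)o1
F7 | step 11 | 2-Ar*-4-oxochroman-5,7-diyl diacetate, racemic | CC(=O)Oc1cc(OC(C)=O)c2C(=O)CC(c3ccc(OCc4ccccc4)c(-c4c(OCc5ccccc5)cc(OCc5ccccc5)c5c(=O)cc(-c6ccc(OC)cc6)oc45)c3)Oc2c1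
F8 | step 11 | 2-Ar*-4-oxo-4H-chromene-5,7-diyl diacetate | CC(=O)Oc1cc(OC(C)=O)c2c(=O)cc(-c3ccc(OCc4ccccc4)c(-c4c(OCc5ccccc5)cc(OCc5ccccc5)c5c(=O)cc(-c6ccc(OC)cc6)oc45)c3)oc2c1
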